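# Proposed total synthesis of rhodisin by ortho-quinone methide cycloaddition

## The problem

Rhodisin (18) is a B-type prodelphinidin: two (−)-epigallocatechin 3-O-gallate units joined by a single bond from C4 of the upper flavan (ring C) to C8 of the lower one (ring D), with a galloyl ester on each C3. The lower unit has the 2R,3R centres of (−)-epigallocatechin (1), which can be bought, so its two stereocentres need only be carried through. The difficulty is upper ring C, which carries three contiguous stereocentres (2R,3R,4R) in the 2,3-cis-3,4-trans, hence 2,4-trans, arrangement. The lower stereocentres lie five or more bonds from upper C4 and cannot be relied on to control it, so the relative configuration of C2, C3 and C4 must be fixed within ring C and the absolute sense by a reagent or by separation of diastereomers. The molecule has sixteen phenolic hydroxyls on pyrogallol- and phloroglucinol-type rings that oxidise readily in base, two esters that cleave under base, C2 centres that epimerise once the phenols are free, and a doubly benzylic C4–C8 bond that acid cleaves. The last step must therefore be a neutral global deprotection, which points to benzyl ethers throughout. Upper C4 is a diarylmethine that joins ring D to ring A, and the ring A carbon next to C4a (C8a) carries the ring oxygen O1, so that O1–C8a–C4a–C4 is the skeleton of an ortho-quinone methide of ring A with ring D on its methide carbon. The two remaining ring C atoms, C2 with ring B and C3 with its oxygen, form a cis-disubstituted alkene, and this is what allows a [4+2] assembly of ring C.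

## Retrosynthesis

**Deprotection and upper gallate.** Rhodisin 18 is traced to its hexadeca-O-benzyl ether 17 by cutting sixteen O–benzyl bonds. Hydrogenolysis is the only deprotection that spares the esters, the interflavan bond and the C2 centres. In 17 the acyl C–O bond of the upper gallate is cut to give alcohol 16 and tri-O-benzylgallic acid 3. The lower gallate is not cut here, because it is already in place from the start of the route. The forward esterification must acylate an axial, flanked secondary alcohol, a case known for benzylated 4→8 dimers.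

**Boron as a stand-in for the C3 oxygen.** Alcohol 16 is traced to the C3 pinacol boronate 15 (C–O back to C–B). An oxygen cannot sit on the dienophile: an enol ester would send the methide carbon to the aryl-bearing carbon and give the isoflavan pattern. Boron carries no lone pair, leaves the styrene polarisation in charge, and is exchanged for hydroxyl with retention.

**Key disconnection.** In 15 the bonds O1–C2 and C3–C4 are cut, which opens upper ring C into the ortho-quinone methide 14 and the (Z)-styryl boronate 13. The neighbouring cut, the C4–C8 bond itself, is the classical one and has strong precedent. It needs two separately activated flavan units, however, and leaves the new cycloaddition idea untested; it is kept as the fallback. The chosen cut forms one ring, two skeletal bonds and three stereocentres at once from an achiral alkene and a fragment whose upper half has no stereocentre. The 2,3-cis relation is stored in the alkene geometry. The forward reaction must deliver four things: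
- regiochemistry, with the boron-bearing carbon bonding to C4;
- suprafacial addition;
- the inside-methide/endo topology that gives 3,4-trans;
- one face of C4.

Methide 14 comes from the ortho-hydroxybenzhydrol 10 by loss of water.

**Benzhydrol.** In 10 the bond between the carbinol carbon and lower C8 is cut, giving the ring D arylmagnesium 8 and the ring A salicylaldehyde as its magnesium phenoxide 9. The other cut, between the carbinol carbon and ring A (a C8 aldehyde plus a phloroglucinol phenoxide), was set aside for three reasons:
- C8 formylation of a 5,7-dialkoxyflavan is less regioselective than C8 halogenation;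
- a phloroglucinol ether offers ortho and para positions;
- the electron-rich product can react on to a triarylmethane under the conditions of its formation.

Magnesium reagent 8 comes from the C8 iodide 5, and this from octa-O-benzyl-EGCG 4. Phenoxide 9 comes from aldehyde 7, made by double benzylation of 2,4,6-trihydroxybenzaldehyde 6. The forward addition must tolerate the gallate ester, which the low-temperature iodine–magnesium exchange allows.

**Lower unit.** In 4 the acyl C–O bond of the gallate is cut, giving penta-O-benzyl-epigallocatechin 2 and the same acid 3 that later supplies the upper gallate. Alcohol 2 comes from (−)-epigallocatechin 1 by etherification of its five phenols. This order is preferred to alkylating all eight phenols of the natural gallate at once, because the aryl ester then never meets the basic benzylation and its three benzyl ethers arrive ready-made. The forward steps need only a carbonate base that leaves the secondary C3 hydroxyl alone and a standard carbodiimide coupling.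

**Dienophile.** In 13 the C–B bond and the alkene hydrogens are removed to give alkyne 12, and the alkyne carbon is removed to give the commercial aldehyde 11. A Z-selective trans-hydroboration sets the geometry on which C2/C3 depends.

## Roads not taken

**Alternative 1:** cut O1–C8a of upper ring C. The precursor is the open-chain silyl-protected diol A2, whose C4 carries two identical 2-bromo-4,6-bis(benzyloxy)phenyl groups and is not yet a stereocentre. An intramolecular copper- or palladium-catalysed C–O coupling of the C2 hydroxyl with one of the two bromides closes ring C to A1, and the choice between the diastereotopic aryl groups creates C4.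
- Merits: aryl etherification is a known way to close a flavan ring C. C2 and C3 are set beforehand in an acyclic diol. The group selection is intramolecular, and the spectator aryl group should prefer to lie trans to the C3 silyloxy group, which is the relation wanted.
- Weak points: the ring left over in A1 is only a bromodibenzyloxyphenyl group. The whole lower unit (an oxygen on the bromine-bearing carbon, lower ring C with two stereocentres, lower ring B, the gallate) must then be built on a crowded arene. Neither half comes from the natural catechin, the route would be roughly twice as long, and the group selection is itself untested.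
- Comparison: its key step has the better precedent and avoids cationic intermediates, which the chosen plan cannot claim. The chosen plan sets against this that one step gives the full skeleton of both units from a fragment that already holds the entire lower flavan gallate.

**Alternative 2:** cut O1–C8a and C4–C4a, so that ring A is delivered as the aryne A4. The C2 alkoxide of the ring D ketone A5 adds to A4 at the future C8a, and the aryl anion formed at C4a closes on the ketone to give the 4-hydroxy-4-aryl flavan A3.
- Merits: two bonds and ring C in one operation. The regiochemistry of alkoxide addition to a 3-alkoxyaryne is inherently the right one. The lower unit is derived from the tea catechin.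
- Weak points: the alkoxide of A5 is that of a beta-hydroxy ketone and can fragment by retro-aldol cleavage between C2 and C3. C3 is enolisable. Most seriously, A3 has the wrong oxidation level at C4: ionic reduction of the tertiary benzylic alcohol would deliver hydride trans to the C3 substituent and leave ring D cis to the C3 oxygen, the 3,4-cis series, which is the opposite of the target. Both C3 oxygens are silyl ethers, so two deprotections and two galloylations follow.
- Comparison: the aryne annulation is a known reaction type, whereas the chosen key step is not. It leaves the hardest stereocentre to a later step with an adverse bias, while the chosen plan sets C4 in the ring-forming event.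

**Alternative 3:** cut the lower C4–C4a bond. The upper unit, with its gallate and with a ring D phenol ether already on C4, carries an epoxide in A7. A Lewis acid opens the epoxide at its terminal carbon by attack of ring D, closing lower ring C and releasing the lower C3 hydroxyl in A6.
- Merits: the upper C4 centre would be set beforehand by the long-established acid-promoted 4-arylation of flavan-3-ols, which is reliably 3,4-trans. The upper unit with its gallate derives from the natural catechin. Friedel–Crafts opening of aryl glycidyl ethers to chroman-3-ols is known.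
- Weak points: the lower unit is built from scratch. A7 requires etherification of a hindered phenol at an electron-rich benzylic carbon with clean inversion, where ionisation would scramble lower C2. The ring closure must choose 6-endo attack at the terminal carbon over 5-exo attack at the internal one. The Lewis acid also threatens the acid-labile C4–aryl bond.
- Comparison: for the C4 stereocentre and for precedent this road is better than the chosen one. The chosen plan sets against it that the lower C2 and C3 are taken untouched from epigallocatechin 1, that no stereocentre is made by substitution at a benzylic carbon, and that the sequence is shorter.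

Key step: step 8

## Route

Remark: both carbinol epimers of 10 are carried on together, since this carbon becomes the trigonal methide carbon of 14. The (R)-acid is taken as the enantiomer matched to the lower unit.

Step 1
Reactants: 1 (−)-epigallocatechin (EGC)
Product: 2 penta-O-benzyl-EGC
Conditions: BnBr (5.5 equiv), K2CO3 (6 equiv), DMF, 0 °C to rt, N2, degassed
Reagents that add atoms: benzyl bromide BrCc1ccccc1
Why: Williamson etherification of the five phenols; carbonate does not deprotonate the secondary C3 alcohol, which stays free as in the known benzylation of flavan-3-ols, and in oxygen-free DMF at or below room temperature the C2 centre should stay untouched.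

Step 2
Reactants: 2 penta-O-benzyl-EGC, 3 3,4,5-tris(benzyloxy)benzoic acid
Product: 4 octa-O-benzyl-EGCG
Conditions: DCC (2 equiv), DMAP (0.5 equiv), CH2Cl2, rt
Reagents that add atoms: none
Why: Steglich esterification through the N-acylpyridinium ion, the standard way to galloylate the axial 3-hydroxyl of benzylated epigallocatechin; acylation on oxygen leaves C2 and C3 unchanged.

Step 3
Reactants: 4 octa-O-benzyl-EGCG
Product: 5 8-iodo-octa-O-benzyl-EGCG
Conditions: N-iodosuccinimide (1.05 equiv), CH2Cl2, −20 to 0 °C, dark
Reagents that add atoms: N-iodosuccinimide O=C1CCC(=O)N1I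
Why: Electrophilic aromatic iodination; C8 (ortho to O1 and to the C7 ether, para to the C5 ether) is the most reactive and less hindered position of the phloroglucinol-type ring, as in the known C8 bromination of 5,7-di-O-benzyl flavan-3-ol derivatives, while the tribenzyloxyphenyl ring is less activated and the gallate ring deactivated.

Step 4
Reactants: 6 2,4,6-trihydroxybenzaldehyde
Product: 7 2,4-bis(benzyloxy)-6-hydroxybenzaldehyde
Conditions: BnBr (2.05 equiv), K2CO3 (2.2 equiv), DMF, rt
Reagents that add atoms: benzyl bromide BrCc1ccccc1
Why: Selective Williamson etherification; after the para and one ortho hydroxyl are benzylated, the last hydroxyl is locked in a hydrogen bond to the formyl group and its phenoxide is a weakly nucleophilic vinylogous carboxylate, so alkylation should stop at the dibenzyl ether.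

Step 5
Reactants: 5 8-iodo-octa-O-benzyl-EGCG, 7 2,4-bis(benzyloxy)-6-hydroxybenzaldehyde
Product: 10 ortho-hydroxybenzhydrol joining ring A to lower C8 (both carbinol epimers), via lower C8 arylmagnesium chloride 8 (not isolated), via chloromagnesium phenoxide of the aldehyde 9 (not isolated)
Conditions: 5, iPrMgCl·LiCl (1.1 equiv), THF, −30 °C; separately 7 (1.5 equiv), t-BuMgCl (1.5 equiv), THF, −78 °C; combine, −30 to 0 °C; pH 7 phosphate buffer
Reagents that add atoms: none
Why: Iodine–magnesium exchange at low temperature tolerates the hindered gallate ester, and Grignard addition to a magnesium-chelated salicylaldehyde is the standard route to ortho-hydroxybenzhydrols, the aldehyde being far more electrophilic than the ester. The carbinol centre forms without control, which does not matter because step 8 destroys it.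

Step 6
Reactants: 11 3,4,5-tris(benzyloxy)benzaldehyde
Product: 12 5-ethynyl-1,2,3-tris(benzyloxy)benzene
Conditions: dimethyl (1-diazo-2-oxopropyl)phosphonate (1.3 equiv), K2CO3 (2 equiv), MeOH/THF, rt
Reagents that add atoms: dimethyl (1-diazo-2-oxopropyl)phosphonate COP(=O)(OC)C(=[N+]=[N-])C(C)=O
Why: Seyferth–Gilbert homologation in the Ohira–Bestmann form; the aldehyde is non-enolisable and the benzyl ethers are inert to methanolic carbonate.

Step 7
Reactants: 12 5-ethynyl-1,2,3-tris(benzyloxy)benzene
Product: 13 (Z)-2-[3,4,5-tris(benzyloxy)phenyl]ethenyl pinacol boronate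
Conditions: HBpin (1.0 equiv), 12 (1.2 equiv), [RhCl(cod)]2 (1.5 mol %), P(iPr)3 (6 mol %), Et3N (1 equiv), cyclohexane, rt
Reagents that add atoms: pinacolborane CC1(C)OBOC1(C)C
Why: Rhodium-catalysed anti-Markovnikov trans-hydroboration of a terminal arylalkyne; it runs through a rhodium vinylidene, so boron and aryl end up cis on the alkene (Z).

Step 8
Reactants: 10 ortho-hydroxybenzhydrol joining ring A to lower C8, 13 (Z)-2-[3,4,5-tris(benzyloxy)phenyl]ethenyl pinacol boronate
Product: 15 trideca-O-benzyl dimer carrying a pinacolboryl group at upper C3 (upper 2S,3R,4R; lower 2R,3R), via ring A ortho-quinone methide 14 (not isolated)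
Conditions: (R)-TRIP [(R)-3,3′-bis(2,4,6-triisopropylphenyl)-1,1′-binaphthyl-2,2′-diyl hydrogen phosphate] (10 mol %), 13 (3 equiv), 4 Å molecular sieves, toluene, 0 °C to rt
Reagents that add atoms: none
Why: Proposed new method: the phosphoric acid dehydrates the electron-rich benzhydrol 10 to the ortho-quinone methide 14 and stays hydrogen-bonded to its carbonyl oxygen, and the alkene of 13 then adds across C4 and O1 in an inverse-electron-demand hetero-Diels–Alder reaction; the closest known reaction type is the Brønsted-acid-catalysed [4+2] addition of ortho-quinone methides, made in the same way from ortho-hydroxybenzhydrols, to styrenes giving 2,4-diarylchromans, which has not been shown for a beta-borylstyrene or with a 2,4-trans outcome. The boron-bearing carbon bonds to the methide carbon (C3–C4) because the charge then building up on the other alkene carbon is benzylic to the tribenzyloxyphenyl ring and beta to the electron-releasing C–B bond, and the ring A oxygen closes on that carbon (O1–C2). Ring C thus closes by a concerted but asynchronous suprafacial [4+2] addition, C–C bonding running ahead of C–O bonding, so the Z geometry of 13 becomes the 2,3-cis relation of the ring B aryl group and boron. The 3,4-trans relation is set by methide geometry and approach: the C5 benzyloxy group of ring A pushes ring D into the inside position of the heterodiene (the Z-methide drawn for 14), and endo approach of the styrene aryl group then puts aryl and boron on the face opposite ring D. The absolute configuration depends on which face of C4 is attacked; this is assigned to the chiral phosphate held at the carbonyl oxygen, and because the lower unit is already chiral the two facial products are diastereomers that can be separated if control is incomplete. Boron is used in place of oxygen on the dienophile because an enol ester would reverse the regiochemistry, while a pinacol boronate does not donate into the alkene and, as a weak Lewis acid, should not bind the phenol and transfer its alkenyl group. The step needs regioselectivity (styrene polarisation), endo selectivity on the inside methide (C5 substituent) and face selectivity (catalyst) together, and the two-aryl methide is stabilised enough to form under acidity that the gallate ester, the benzyl ethers and the C–B bond should tolerate.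

Step 9
Reactants: 15 trideca-O-benzyl dimer carrying a pinacolboryl group at upper C3
Product: 16 trideca-O-benzyl dimer with free upper C3 hydroxyl (upper 2R,3R,4R; lower 2R,3R)
Conditions: NaBO3·4H2O (5 equiv), THF/H2O (1:1), rt
Reagents that add atoms: sodium perborate (NaBO3) [Na+].[O-]OB=O
Why: Oxidation of the C–B bond by 1,2-shift of carbon from boron to oxygen, which proceeds with retention and so gives the 3R alcohol. Perborate is mild enough to spare the lower gallate, and the axial C–B bond is gauche, not anti-periplanar, to the C2–O1 bond, which disfavours ring-opening beta-elimination.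

Step 10
Reactants: 16 trideca-O-benzyl dimer with free upper C3 hydroxyl, 3 3,4,5-tris(benzyloxy)benzoic acid
Product: 17 hexadeca-O-benzylrhodisin
Conditions: DCC (3 equiv), DMAP (1 equiv), CH2Cl2, rt
Reagents that add atoms: none
Why: Steglich esterification through the N-acylpyridinium ion, a known way to galloylate the hindered axial 3-hydroxyl of benzylated 4→8 flavan-3-ol dimers; acylation on oxygen leaves all stereocentres unchanged.

Step 11
Reactants: 17 hexadeca-O-benzylrhodisin
Product: 18 rhodisin
Conditions: H2 (1 atm), Pd(OH)2 on carbon, THF/MeOH/H2O, rt; filtration, lyophilisation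
Reagents that add atoms: none
Why: Hydrogenolysis of all sixteen benzyl ethers under neutral conditions, which the aryl esters, the C4–C8 bond and the C2 centres survive, as known for benzylated proanthocyanidin gallates.

## Compound list

1 | (−)-epigallocatechin (EGC), 2R,3R | Oc1cc(O)c2c(c1)O[C@H](c1cc(O)c(O)c(O)c1)[C@H](O)C2 | starting material
2 | penta-O-benzyl-EGC: (2R,3R)-5,7-bis(benzyloxy)-2-[3,4,5-tris(benzyloxy)phenyl]chroman-3-ol | c9ccccc9COc1cc(OCc9ccccc9)c2c(c1)O[C@H](c5cc(OCc9ccccc9)c(OCc9ccccc9)c(OCc9ccccc9)c5)[C@H](O)C2 | intermediate
3 | 3,4,5-tris(benzyloxy)benzoic acid | OC(=O)c1cc(OCc2ccccc2)c(OCc2ccccc2)c(OCc2ccccc2)c1 | starting material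
4 | octa-O-benzyl-EGCG: (2R,3R)-5,7-bis(benzyloxy)-2-[3,4,5-tris(benzyloxy)phenyl]chroman-3-yl 3,4,5-tris(benzyloxy)benzoate | c9ccccc9COc1cc(OCc9ccccc9)c2c(c1)O[C@H](c5cc(OCc9ccccc9)c(OCc9ccccc9)c(OCc9ccccc9)c5)[C@H](OC(=O)c6cc(OCc9ccccc9)c(OCc9ccccc9)c(OCc9ccccc9)c6)C2 | intermediate
5 | 8-iodo-octa-O-benzyl-EGCG (2R,3R) | c9ccccc9COc1cc(OCc9ccccc9)c2c(c1I)O[C@H](c5cc(OCc9ccccc9)c(OCc9ccccc9)c(OCc9ccccc9)c5)[C@H](OC(=O)c6cc(OCc9ccccc9)c(OCc9ccccc9)c(OCc9ccccc9)c6)C2 | intermediate
6 | 2,4,6-trihydroxybenzaldehyde | O=Cc1c(O)cc(O)cc1O | starting material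
7 | 2,4-bis(benzyloxy)-6-hydroxybenzaldehyde | O=Cc1c(O)cc(OCc9ccccc9)cc1OCc9ccccc9 | intermediate
8 | C8 arylmagnesium chloride of octa-O-benzyl-EGCG (LiCl complex, not isolated) | c9ccccc9COc1cc(OCc9ccccc9)c2c(c1[Mg]Cl)O[C@H](c5cc(OCc9ccccc9)c(OCc9ccccc9)c(OCc9ccccc9)c5)[C@H](OC(=O)c6cc(OCc9ccccc9)c(OCc9ccccc9)c(OCc9ccccc9)c6)C2 | intermediate
9 | chloromagnesium phenoxide of 2,4-bis(benzyloxy)-6-hydroxybenzaldehyde (not isolated) | O=Cc1c(O[Mg]Cl)cc(OCc9ccccc9)cc1OCc9ccccc9 | intermediate
10 | (2R,3R)-8-{[2,4-bis(benzyloxy)-6-hydroxyphenyl](hydroxy)methyl}-5,7-bis(benzyloxy)-2-[3,4,5-tris(benzyloxy)phenyl]chroman-3-yl 3,4,5-tris(benzyloxy)benzoate, both carbinol epimers | OC(c2c(O)cc(OCc9ccccc9)cc2OCc9ccccc9)c3c(OCc9ccccc9)cc(OCc9ccccc9)c4c3O[C@H](c5cc(OCc9ccccc9)c(OCc9ccccc9)c(OCc9ccccc9)c5)[C@H](OC(=O)c6cc(OCc9ccccc9)c(OCc9ccccc9)c(OCc9ccccc9)c6)C4 | intermediate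
11 | 3,4,5-tris(benzyloxy)benzaldehyde | O=Cc1cc(OCc2ccccc2)c(OCc2ccccc2)c(OCc2ccccc2)c1 | starting material
12 | 5-ethynyl-1,2,3-tris(benzyloxy)benzene | C#Cc1cc(OCc2ccccc2)c(OCc2ccccc2)c(OCc2ccccc2)c1 | intermediate
13 | 4,4,5,5-tetramethyl-2-{(Z)-2-[3,4,5-tris(benzyloxy)phenyl]ethenyl}-1,3,2-dioxaborolane | C(/B1OC(C)(C)C(C)(C)O1)=C/c1cc(OCc2ccccc2)c(OCc2ccccc2)c(OCc2ccccc2)c1 | intermediate
14 | ring A ortho-quinone methide: (2R,3R)-8-{(Z)-[2,4-bis(benzyloxy)-6-oxocyclohexa-2,4-dien-1-ylidene]methyl}-5,7-bis(benzyloxy)-2-[3,4,5-tris(benzyloxy)phenyl]chroman-3-yl 3,4,5-tris(benzyloxy)benzoate (ring D on the carbonyl side; not isolated) | O=C1C=C(OCc9ccccc9)C=C(OCc9ccccc9)/C1=C/c3c(OCc9ccccc9)cc(OCc9ccccc9)c4c3O[C@H](c5cc(OCc9ccccc9)c(OCc9ccccc9)c(OCc9ccccc9)c5)[C@H](OC(=O)c6cc(OCc9ccccc9)c(OCc9ccccc9)c(OCc9ccccc9)c6)C4 | intermediate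
15 | trideca-O-benzyl dimer with pinacolboryl at upper C3: upper unit (2S,3R,4R)-5,7-bis(benzyloxy)-3-(4,4,5,5-tetramethyl-1,3,2-dioxaborolan-2-yl)-2-[3,4,5-tris(benzyloxy)phenyl]chroman-4-yl at C8 of octa-O-benzyl-EGCG (2R,3R); 2,3-cis-3,4-trans, the descriptor at C2 being S only because boron ranks below carbon | c9ccccc9COc5cc(cc(OCc9ccccc9)c5OCc9ccccc9)[C@H]1Oc2cc(OCc9ccccc9)cc(OCc9ccccc9)c2[C@H](c3c(OCc9ccccc9)cc(OCc9ccccc9)c4c3O[C@H](c5cc(OCc9ccccc9)c(OCc9ccccc9)c(OCc9ccccc9)c5)[C@H](OC(=O)c6cc(OCc9ccccc9)c(OCc9ccccc9)c(OCc9ccccc9)c6)C4)[C@H]1B7OC(C)(C)C(C)(C)O7 | intermediate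
16 | trideca-O-benzyl dimer with free upper C3 hydroxyl (upper 2R,3R,4R; lower 2R,3R, lower 3-O-gallate) | c9ccccc9COc5cc(cc(OCc9ccccc9)c5OCc9ccccc9)[C@H]1Oc2cc(OCc9ccccc9)cc(OCc9ccccc9)c2[C@H](c3c(OCc9ccccc9)cc(OCc9ccccc9)c4c3O[C@H](c5cc(OCc9ccccc9)c(OCc9ccccc9)c(OCc9ccccc9)c5)[C@H](OC(=O)c6cc(OCc9ccccc9)c(OCc9ccccc9)c(OCc9ccccc9)c6)C4)[C@H]1O | intermediate
17 | hexadeca-O-benzylrhodisin (upper 2R,3R,4R; lower 2R,3R) | c9ccccc9COc5cc(cc(OCc9ccccc9)c5OCc9ccccc9)[C@H]1Oc2cc(OCc9ccccc9)cc(OCc9ccccc9)c2[C@H](c3c(OCc9ccccc9)cc(OCc9ccccc9)c4c3O[C@H](c5cc(OCc9ccccc9)c(OCc9ccccc9)c(OCc9ccccc9)c5)[C@H](OC(=O)c6cc(OCc9ccccc9)c(OCc9ccccc9)c(OCc9ccccc9)c6)C4)[C@H]1OC(=O)c7cc(OCc9ccccc9)c(OCc9ccccc9)c(OCc9ccccc9)c7 | intermediate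
18 | rhodisin: epigallocatechin 3-O-gallate-(4β→8)-epigallocatechin 3-O-gallate (upper 2R,3R,4R; lower 2R,3R) | O=C(O[C@@H]1[C@@H](c2c(O)cc(O)c3c2O[C@H](c2cc(O)c(O)c(O)c2)[C@H](OC(=O)c2cc(O)c(O)c(O)c2)C3)c2c(O)cc(O)cc2O[C@@H]1c1cc(O)c(O)c(O)c1)c1cc(O)c(O)c(O)c1 | target

## Step count and risk

Total: 11 steps. Longest linear sequence: 8 steps (1, 2, 3, 5, 8, 9, 10, 11) from (−)-epigallocatechin. Step 4 and steps 6–7 are side branches.

Least certain steps, most uncertain first:

**Step 8 (key step).** Several things may go wrong.
- The cis-disubstituted, boron-bearing styrene may be too weak a nucleophile for a methide stabilised by two trioxygenated aryl groups, so that no addition takes place.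
- If the acid drives a fully ionic, stepwise addition, bond rotation in the benzylic cation before ring closure would erode the 2,3-cis relation.
- Inside-methide/endo control may fail and give the all-cis (4α) isomer.
- Facial control by the catalyst may be poor; the other enantiomer of the acid would be tried first.
- Loss of boron from the beta-boryl cation would open the way to a 4-styryl phenol.

Fallback (known chemistry, abandons the cycloaddition): it sets out from 4 and returns at 17. Oxidation of 4 with DDQ in the presence of 2-ethoxyethanol (CH2Cl2, rt) should give the C4 ether, 4-(2-ethoxyethoxy)-octa-O-benzyl-EGCG F1. TMSOTf (CH2Cl2, −78 °C) ionises F1 to the C4 cation, and C8 of a second portion of 4, used in excess, attacks it trans to the C3 gallate. This gives 17 directly and makes steps 3 to 10 unnecessary.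

**Step 5.** The hindered, doubly ortho-substituted arylmagnesium may add only slowly to the electron-rich phenoxide-aldehyde. Warming to force the addition invites attack on the gallate ester or simple protonation back to 4. The product may also ionise on work-up or on silica. Fallback: it sets out from 7 and returns at 10. Allylation (allyl bromide, K2CO3, DMF) gives 2-(allyloxy)-4,6-bis(benzyloxy)benzaldehyde F2, an ordinary aldehyde without phenoxide deactivation. Addition of 8 (THF, −30 °C) gives the O-allyl benzhydrol F3. Pd(PPh3)4 with morpholine (THF, rt) then removes the allyl group under neutral conditions to give 10.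

**Step 9.** The axial, flanked secondary boronate may be oxidised slowly, and longer exposure to basic peroxide risks hydrolysis of the lower gallate or base-induced ring-opening elimination. Fallback: it sets out from 15 and returns at 16. KHF2 (MeOH/THF/H2O, rt) converts the pinacol boronate into the potassium trifluoroborate F4. KHSO5 (as Oxone, 2KHSO5·KHSO4·K2SO4; acetone/H2O, rt) then oxidises the C–B bond with retention and without added base.

**Step 7.** The trans-hydroboration may give incomplete Z selectivity, or the electron-rich Z-styryl boronate may isomerise during isolation. Either would feed the 2,3-trans series into step 8. Fallback: it sets out from 12 and returns at 13. Deprotonation (n-BuLi, THF, −78 °C), trapping with 2-isopropoxy-4,4,5,5-tetramethyl-1,3,2-dioxaborolane and quenching with HCl in ether give the alkynyl pinacol boronate F5. Syn-hydrozirconation with Cp2Zr(H)Cl (THF, rt) places zirconium on the boron-bearing carbon, and protonolysis with water gives 13 with aryl and boron cis by construction.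

**Step 1.** Benzylation of a free polyphenol in base may suffer from air oxidation of the pyrogallol ring, C-benzylation of ring A, or epimerisation at C2 before the 4′-oxygen is capped. Fallback: it sets out from 1 and returns at 2. Ac2O/pyridine gives the air-stable EGC hexaacetate F6. BnBr, K2CO3 and a measured amount of water in DMF then cleave the five aryl acetates one after another and benzylate each phenoxide as it is released, so that free polyphenoxide never accumulates; the secondary alkyl acetate is far less reactive and should stay, giving 3-O-acetyl-penta-O-benzyl-EGC F7. K2CO3 in MeOH/THF (rt) then removes the C3 acetate to give 2.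

## Further compounds

F1 | step 8 | 4-(2-ethoxyethoxy)-octa-O-benzyl-EGCG (2,3-cis-3,4-trans) | c9ccccc9COc5cc(cc(OCc9ccccc9)c5OCc9ccccc9)[C@H]1Oc2cc(OCc9ccccc9)cc(OCc9ccccc9)c2[C@H](OCCOCC)[C@H]1OC(=O)c6cc(OCc9ccccc9)c(OCc9ccccc9)c(OCc9ccccc9)c6
F2 | step 5 | 2-(allyloxy)-4,6-bis(benzyloxy)benzaldehyde | O=Cc1c(OCC=C)cc(OCc9ccccc9)cc1OCc9ccccc9
F3 | step 5 | O-allyl benzhydrol (ring A phenol as allyl ether, both carbinol epimers) | OC(c2c(OCC=C)cc(OCc9ccccc9)cc2OCc9ccccc9)c3c(OCc9ccccc9)cc(OCc9ccccc9)c4c3O[C@H](c5cc(OCc9ccccc9)c(OCc9ccccc9)c(OCc9ccccc9)c5)[C@H](OC(=O)c6cc(OCc9ccccc9)c(OCc9ccccc9)c(OCc9ccccc9)c6)C4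
F4 | step 9 | potassium trifluoroborate of the upper C3 boryl dimer | c9ccccc9COc5cc(cc(OCc9ccccc9)c5OCc9ccccc9)[C@H]1Oc2cc(OCc9ccccc9)cc(OCc9ccccc9)c2[C@H](c3c(OCc9ccccc9)cc(OCc9ccccc9)c4c3O[C@H](c5cc(OCc9ccccc9)c(OCc9ccccc9)c(OCc9ccccc9)c5)[C@H](OC(=O)c6cc(OCc9ccccc9)c(OCc9ccccc9)c(OCc9ccccc9)c6)C4)[C@H]1[B-](F)(F)F.[K+]
F5 | step 7 | 4,4,5,5-tetramethyl-2-{[3,4,5-tris(benzyloxy)phenyl]ethynyl}-1,3,2-dioxaborolane | CC1(C)OB(C#Cc2cc(OCc3ccccc3)c(OCc3ccccc3)c(OCc3ccccc3)c2)OC1(C)C
F6 | step 1 | EGC hexaacetate (2R,3R) | CC(=O)Oc1cc(OC(C)=O)c2c(c1)O[C@H](c1cc(OC(C)=O)c(OC(C)=O)c(OC(C)=O)c1)[C@H](OC(C)=O)C2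
F7 | step 1 | 3-O-acetyl-penta-O-benzyl-EGC (2R,3R) | c9ccccc9COc1cc(OCc9ccccc9)c2c(c1)O[C@H](c5cc(OCc9ccccc9)c(OCc9ccccc9)c(OCc9ccccc9)c5)[C@H](OC(C)=O)C2
A1 | alternative 1 | upper flavan with C3 tert-butyldimethylsilyl ether and a 2-bromo-4,6-bis(benzyloxy)phenyl group on C4 | c9ccccc9COc5cc(cc(OCc9ccccc9)c5OCc9ccccc9)[C@H]1Oc2cc(OCc9ccccc9)cc(OCc9ccccc9)c2[C@H](c3c(Br)cc(OCc9ccccc9)cc3OCc9ccccc9)[C@H]1O[Si](C)(C)C(C)(C)C
A2 | alternative 1 | (1R,2R)-3,3-bis[2-bromo-4,6-bis(benzyloxy)phenyl]-2-(tert-butyldimethylsilyloxy)-1-[3,4,5-tris(benzyloxy)phenyl]propan-1-ol | c9ccccc9COc5cc(cc(OCc9ccccc9)c5OCc9ccccc9)[C@@H](O)[C@H](O[Si](C)(C)C(C)(C)C)C(c2c(Br)cc(OCc9ccccc9)cc2OCc9ccccc9)c3c(Br)cc(OCc9ccccc9)cc3OCc9ccccc9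
A3 | alternative 2 | 4-hydroxy-4-aryl flavan dimer with triisopropylsilyl ethers on both C3 oxygens (both C4 epimers) | c9ccccc9COc5cc(cc(OCc9ccccc9)c5OCc9ccccc9)[C@H]1Oc2cc(OCc9ccccc9)cc(OCc9ccccc9)c2C(O)(c3c(OCc9ccccc9)cc(OCc9ccccc9)c4c3O[C@H](c5cc(OCc9ccccc9)c(OCc9ccccc9)c(OCc9ccccc9)c5)[C@H](O[Si](C(C)C)(C(C)C)C(C)C)C4)[C@H]1O[Si](C(C)C)(C(C)C)C(C)C
A4 | alternative 2 | 3,5-bis(benzyloxy)benzyne | C1#CC(OCc9ccccc9)=CC(OCc9ccccc9)=C1
A5 | alternative 2 | ring D aryl ketone: lower unit acylated at C8 by a 3-hydroxy-2-(triisopropylsilyloxy)-3-[3,4,5-tris(benzyloxy)phenyl]propanoyl group | c9ccccc9COc5cc(cc(OCc9ccccc9)c5OCc9ccccc9)[C@@H](O)[C@H](O[Si](C(C)C)(C(C)C)C(C)C)C(=O)c3c(OCc9ccccc9)cc(OCc9ccccc9)c4c3O[C@H](c5cc(OCc9ccccc9)c(OCc9ccccc9)c(OCc9ccccc9)c5)[C@H](O[Si](C(C)C)(C(C)C)C(C)C)C4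
A6 | alternative 3 | perbenzylated dimer with gallate on upper C3 and free hydroxyl on lower C3 | c9ccccc9COc5cc(cc(OCc9ccccc9)c5OCc9ccccc9)[C@H]1Oc2cc(OCc9ccccc9)cc(OCc9ccccc9)c2[C@H](c3c(OCc9ccccc9)cc(OCc9ccccc9)c4c3O[C@H](c5cc(OCc9ccccc9)c(OCc9ccccc9)c(OCc9ccccc9)c5)[C@H](O)C4)[C@H]1OC(=O)c6cc(OCc9ccccc9)c(OCc9ccccc9)c(OCc9ccccc9)c6
A7 | alternative 3 | upper perbenzylated EGCG unit whose C4 aryl group carries an aryl 1-aryl-2,3-epoxypropyl ether | c9ccccc9COc5cc(cc(OCc9ccccc9)c5OCc9ccccc9)[C@H]1Oc2cc(OCc9ccccc9)cc(OCc9ccccc9)c2[C@H](c3c(OCc9ccccc9)cc(OCc9ccccc9)cc3O[C@H](c5cc(OCc9ccccc9)c(OCc9ccccc9)c(OCc9ccccc9)c5)[C@H]4CO4)[C@H]1OC(=O)c6cc(OCc9ccccc9)c(OCc9ccccc9)c(OCc9ccccc9)c6
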